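**Strategy.** The route rests on disconnecting the O1–C2 bond of the dihydropyran ring. An all-cis 2,4,6-trisubstituted tetrahydropyran, assembled in one three-component Prins/Friedel–Crafts step, already carries every aromatic ring and the C4 and carbinol stereocentres. Acid then ionises its C2–O bond, which is benzylic to the 4-oxygenated C2 aryl ring, and the neighbouring ring A phenol recloses the cation to the benzopyran ring, releasing the side-chain alcohol. Because this para-alkoxybenzylic C2–O1 bond ionises reversibly, both C2 epimers drain into the 2,4-trans chroman, in which the C4 chain lies pseudoaxial away from the peri C5 oxygen. O-Methylation, Claisen–Schmidt condensation and deallylation finish the synthesis.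

Key step: step 6

Assumption: (−)-B-allyldiisopinocampheylborane is taken as the commercial pentane solution, and the 2,4-trans chroman is taken to be the more stable C2 epimer because of the peri C5 oxygen.

**Step 1**
Reactants: 1 3-(4-hydroxyphenyl)propan-1-ol; 2 allyl bromide
Product: 3 3-[4-(allyloxy)phenyl]propan-1-ol
Conditions: K2CO3, acetone, reflux
Reagents that add atoms: allyl bromide (2), C=CCBr
Why: Williamson etherification in which K2CO3 deprotonates only the phenol, so the primary alcohol should stay free.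

**Step 2**
Reactants: 3 3-[4-(allyloxy)phenyl]propan-1-ol
Product: 4 3-[4-(allyloxy)phenyl]propanal
Conditions: TEMPO (cat.), PhI(OAc)2, CH2Cl2, rt
Reagents that add atoms: none
Why: Oxoammonium (TEMPO) oxidation of a primary alcohol, which should stop at the aldehyde and leave the allyl ether untouched.

**Step 3**
Reactants: 4 3-[4-(allyloxy)phenyl]propanal; 5 (−)-B-allyldiisopinocampheylborane
Product: 7 (3R)-1-[4-(allyloxy)phenyl]hex-5-en-3-ol, via borinate ester 6 (not isolated)
Conditions: Et2O, −78 °C; then NaOH, H2O2, 0 °C to rt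
Reagents that add atoms: (−)-B-allyldiisopinocampheylborane (5), C=CCB([C@@H]1C[C@@H]2C[C@@H](C2(C)C)[C@H]1C)[C@@H]1C[C@@H]2C[C@@H](C2(C)C)[C@H]1C
Why: Brown allylboration through a chair Zimmerman–Traxler transition state, in which the reagent derived from (+)-α-pinene delivers the allyl group to the Si face of the aldehyde and so sets the (R) carbinol centre.

**Step 4**
Reactants: 8 2,4,6-trihydroxyacetophenone; 2 allyl bromide
Product: 9 1-[4-(allyloxy)-2,6-dihydroxyphenyl]ethanone
Conditions: K2CO3 (1 equiv), DMF, 0 °C to rt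
Reagents that add atoms: allyl bromide (2), C=CCBr
Why: Williamson mono-etherification at the 4-hydroxyl, which is para to the acetyl group and not hydrogen-bonded to it, hence the most acidic and the most nucleophilic of the three.

**Step 5**
Reactants: 7 (3R)-1-[4-(allyloxy)phenyl]hex-5-en-3-ol; 10 4-(allyloxy)benzaldehyde; 9 1-[4-(allyloxy)-2,6-dihydroxyphenyl]ethanone
Product: 13 1-[4-(allyloxy)-3-[(2R,4S,6R)-2-[4-(allyloxy)phenyl]-6-[2-[4-(allyloxy)phenyl]ethyl]tetrahydropyran-4-yl]-2,6-dihydroxyphenyl]ethanone (all-cis tetrahydropyran), via oxocarbenium ion 11 (not isolated), via tetrahydropyranyl cation 12 (not isolated)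
Conditions: BF3·OEt2, CH2Cl2, −78 to −20 °C (9 in excess)
Reagents that add atoms: 4-(allyloxy)benzaldehyde (10), O=Cc1ccc(OCC=C)cc1; ketone 9, CC(=O)c1c(O)cc(OCC=C)cc1O
Why: Prins cyclisation followed by Friedel–Crafts capture, in which the (E)-oxocarbenium ion closes through a chair with both substituents equatorial and the C4 cation is attacked equatorially by one of the two equivalent free ring positions of the symmetric phenol 9, so the carbinol centre of 7 should fix C2 and C4 in the all-cis (2R,4S,6R) arrangement with no regiochemical choice on ring A.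

**Step 6**
Reactants: 13 all-cis tetrahydropyran
Product: 16 1-[(2R,4S)-5-(allyloxy)-2-[4-(allyloxy)phenyl]-4-[(2R)-4-[4-(allyloxy)phenyl]-2-hydroxybutyl]-7-hydroxychroman-8-yl]ethanone, via benzylic cation 14 (not isolated), via cis chroman epimer 15 (not isolated)
Conditions: TsOH·H2O (0.2 equiv), ClCH2CH2Cl (0.01 M), 50 °C
Reagents that add atoms: none
Why: TsOH protonates the tetrahydropyran oxygen of 13 and the C2–O bond, benzylic to the para-allyloxyphenyl ring, ionises to the open cation 14, which is captured by the ring A hydroxyl ortho to the ring junction (the only one in reach, the other ortho oxygen being allylated) to form the O1–C2 bond. The closest known reaction type is the acid-catalysed SN1 transetherification by which 2-aryl tetrahydropyrans and flavans epimerise at their benzylic ether carbon, run here as a ring-chain isomerisation. The benzopyran ring closes in a 6-exo-trig mode through a chair-like transition state on the trigonal cation. C2 is set under thermodynamic control: the chroman C2–O1 bond re-ionises under the same conditions, so the cis epimer 15 returns to 14 and the material should collect in the 2,4-trans isomer 16, whose C2 aryl group is pseudoequatorial while the C4 chain is pseudoaxial and so avoids peri strain with the C5 allyloxy group; C4 and the carbinol centre are not touched. The step needs the chroman over return to the tetrahydropyran and O-capture over bimolecular C-alkylation: 16 keeps the hydrogen bond between the acetyl group and the C7 hydroxyl, gains a freely rotating chain and loses the congestion of a doubly ortho-substituted aryl group on the tetrahydropyran, and high dilution disfavours intermolecular Friedel–Crafts capture.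

**Step 7**
Reactants: 16 2,4-trans chroman; 17 methyl iodide
Product: 18 1-[(2R,4S)-5-(allyloxy)-2-[4-(allyloxy)phenyl]-4-[(2R)-4-[4-(allyloxy)phenyl]-2-hydroxybutyl]-7-methoxychroman-8-yl]ethanone
Conditions: K2CO3, acetone, reflux
Reagents that add atoms: methyl iodide (17), CI
Why: Williamson methylation of the only free phenol (the chelated C7 hydroxyl, hence the heating), while the secondary alcohol is not deprotonated by K2CO3.

**Step 8**
Reactants: 18 methyl ether; 10 4-(allyloxy)benzaldehyde
Product: 19 (E)-1-[(2R,4S)-5-(allyloxy)-2-[4-(allyloxy)phenyl]-4-[(2R)-4-[4-(allyloxy)phenyl]-2-hydroxybutyl]-7-methoxychroman-8-yl]-3-[4-(allyloxy)phenyl]prop-2-en-1-one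
Conditions: KOH, EtOH, rt
Reagents that add atoms: 4-(allyloxy)benzaldehyde (10), O=Cc1ccc(OCC=C)cc1
Why: Claisen–Schmidt condensation of a methyl ketone that carries no free phenol with a non-enolisable aldehyde, whose E1cB dehydration should give the (E)-enone, and the C2 ether cannot open under base because its aryl group is allyl-protected.

**Step 9**
Reactants: 19 tetraallyl chalcone
Product: 20 (E)-1-[(2R,4S)-5-hydroxy-4-[(2R)-2-hydroxy-4-(4-hydroxyphenyl)butyl]-2-(4-hydroxyphenyl)-7-methoxychroman-8-yl]-3-(4-hydroxyphenyl)prop-2-en-1-one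
Conditions: Pd(PPh3)4 (cat.), morpholine, THF, rt
Reagents that add atoms: none
Why: Tsuji–Trost deallylation, in which zerovalent palladium ionises each aryl allyl ether to a π-allyl complex and a phenoxide and morpholine takes up the allyl group, under neutral conditions that should spare the enone, the benzylic aryl ether and all three stereocentres.

**Compound list**

1 | 3-(4-hydroxyphenyl)propan-1-ol | OCCCc1ccc(O)cc1 | starting material
2 | allyl bromide | C=CCBr | starting material
3 | 3-[4-(allyloxy)phenyl]propan-1-ol | OCCCc1ccc(OCC=C)cc1 | intermediate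
4 | 3-[4-(allyloxy)phenyl]propanal | O=CCCc1ccc(OCC=C)cc1 | intermediate
5 | (−)-B-allyldiisopinocampheylborane | C=CCB([C@@H]1C[C@@H]2C[C@@H](C2(C)C)[C@H]1C)[C@@H]1C[C@@H]2C[C@@H](C2(C)C)[C@H]1C | starting material
6 | (3R)-1-[4-(allyloxy)phenyl]hex-5-en-3-yl diisopinocampheylborinate | C=CC[C@@H](CCc1ccc(OCC=C)cc1)OB([C@@H]1C[C@@H]2C[C@@H](C2(C)C)[C@H]1C)[C@@H]1C[C@@H]2C[C@@H](C2(C)C)[C@H]1C | intermediate
7 | (3R)-1-[4-(allyloxy)phenyl]hex-5-en-3-ol | C=CC[C@H](O)CCc1ccc(OCC=C)cc1 | intermediate
8 | 2,4,6-trihydroxyacetophenone | CC(=O)c1c(O)cc(O)cc1O | starting material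
9 | 1-[4-(allyloxy)-2,6-dihydroxyphenyl]ethanone | CC(=O)c1c(O)cc(OCC=C)cc1O | intermediate
10 | 4-(allyloxy)benzaldehyde | O=Cc1ccc(OCC=C)cc1 | starting material
11 | (E)-oxocarbenium ion formed from 7 and 10 by loss of water | C=CC[C@@H](CCc1ccc(OCC=C)cc1)/[O+]=C/c1ccc(OCC=C)cc1 | intermediate
12 | 2,6-cis-2-[4-(allyloxy)phenyl]-6-[2-[4-(allyloxy)phenyl]ethyl]tetrahydropyran-4-yl cation | C=CCOc1ccc(CC[C@@H]2C[CH+]C[C@H](c3ccc(OCC=C)cc3)O2)cc1 | intermediate
13 | 1-[4-(allyloxy)-3-[(2R,4S,6R)-2-[4-(allyloxy)phenyl]-6-[2-[4-(allyloxy)phenyl]ethyl]tetrahydropyran-4-yl]-2,6-dihydroxyphenyl]ethanone | C=CCOc1ccc(CC[C@@H]2C[C@H](c3c(O)c(C(C)=O)c(O)cc3OCC=C)C[C@H](c3ccc(OCC=C)cc3)O2)cc1 | intermediate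
14 | open-chain para-allyloxybenzylic cation at C1 of the heptane chain, side-chain hydroxyl free | C=CCOc1ccc(cc1)[CH+]C[C@@H](c1c(O)c(C(C)=O)c(O)cc1OCC=C)C[C@H](O)CCc1ccc(OCC=C)cc1 | intermediate
15 | 1-[(2S,4S)-5-(allyloxy)-2-[4-(allyloxy)phenyl]-4-[(2R)-4-[4-(allyloxy)phenyl]-2-hydroxybutyl]-7-hydroxychroman-8-yl]ethanone (2,4-cis epimer) | CC(=O)c1c(O)cc(OCC=C)c2c1O[C@H](c1ccc(OCC=C)cc1)C[C@@H]2C[C@H](O)CCc1ccc(OCC=C)cc1 | intermediate
16 | 1-[(2R,4S)-5-(allyloxy)-2-[4-(allyloxy)phenyl]-4-[(2R)-4-[4-(allyloxy)phenyl]-2-hydroxybutyl]-7-hydroxychroman-8-yl]ethanone | CC(=O)c1c(O)cc(OCC=C)c2c1O[C@@H](c1ccc(OCC=C)cc1)C[C@@H]2C[C@H](O)CCc1ccc(OCC=C)cc1 | intermediate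
17 | methyl iodide | CI | starting material
18 | 1-[(2R,4S)-5-(allyloxy)-2-[4-(allyloxy)phenyl]-4-[(2R)-4-[4-(allyloxy)phenyl]-2-hydroxybutyl]-7-methoxychroman-8-yl]ethanone | COc1cc(OCC=C)c2c(c1C(C)=O)O[C@@H](c1ccc(OCC=C)cc1)C[C@@H]2C[C@H](O)CCc1ccc(OCC=C)cc1 | intermediate
19 | (E)-1-[(2R,4S)-5-(allyloxy)-2-[4-(allyloxy)phenyl]-4-[(2R)-4-[4-(allyloxy)phenyl]-2-hydroxybutyl]-7-methoxychroman-8-yl]-3-[4-(allyloxy)phenyl]prop-2-en-1-one | COc1cc(OCC=C)c2c(c1C(=O)/C=C/c1ccc(OCC=C)cc1)O[C@@H](c1ccc(OCC=C)cc1)C[C@@H]2C[C@H](O)CCc1ccc(OCC=C)cc1 | intermediate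
20 | (E)-1-[(2R,4S)-5-hydroxy-4-[(2R)-2-hydroxy-4-(4-hydroxyphenyl)butyl]-2-(4-hydroxyphenyl)-7-methoxychroman-8-yl]-3-(4-hydroxyphenyl)prop-2-en-1-one | COc1cc(O)c2c(c1C(=O)/C=C/c1ccc(O)cc1)O[C@@H](c1ccc(O)cc1)C[C@@H]2C[C@H](O)CCc1ccc(O)cc1 | target

**Step count.** Total: 9 steps. Longest linear sequence: 8 steps (steps 1, 2, 3, 5, 6, 7, 8, 9); step 4 is a one-step side branch.

**Steps most likely to fail**

1. Step 6. The ring-chain equilibrium may stop short of the chroman side, because the liberated side-chain alcohol can recapture the benzylic cation, and bimolecular alkylation of ring A may compete. The fallback blocks that alcohol before the cation is formed and sets out from 13. Ac2O with catalytic Sc(OTf)3 in MeCN at 0 °C should cleave the benzylic ether acylatively and acetylate both phenols, giving the open-chain (1RS,3S,5R) tetraacetate F1 as a C1 epimer pair. Pyrrolidine in CH2Cl2 at 0 °C should remove only the two aryl acetates to give the diphenol diacetate F2. TsOH in ClCH2CH2Cl then ionises the benzylic acetate, and the phenol closes the cation, with no alcohol left to compete, to the chroman side-chain acetate F3 under the same thermodynamic control at C2. K2CO3 in MeOH cleaves the remaining acetate and the route is rejoined at 16.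

2. Step 5. Free aldehyde may condense directly with the electron-rich phenol, the stabilised oxocarbenium ion may cyclise sluggishly, and the product may be alkylated a second time. The fallback removes the free aldehyde and water from the coupling and sets out from 7. Esterification with 4-(allyloxy)benzoic acid (DCC, DMAP, CH2Cl2) gives the (3R) ester F4. Reductive acetylation (iBu2AlH, CH2Cl2, −78 °C; then Ac2O, pyridine, DMAP) gives the α-acetoxy ether F5 as a mixture at the acetal carbon. BF3·OEt2 with excess 9 in CH2Cl2 at −78 to −20 °C ionises F5 to the same oxocarbenium ion, and Prins cyclisation with Friedel–Crafts capture rejoins the route at 13.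

3. Step 9. Allyl transfer from the π-allyl complex to carbon of the electron-rich ring A, or amine addition to the enone, may erode the fourfold deprotection. The fallback avoids π-allyl intermediates and sets out from 19. [Ir(cod)(PMePh2)2]PF6, activated with H2, in THF at rt should isomerise the four allyl ethers to the tetrakis[(E)-prop-1-enyl] ether F6. Pyridinium p-toluenesulfonate in MeOH at rt then cleaves the aryl enol ethers and gives 20.

**Further compounds**

F1 | step 6 | (1RS,3S,5R)-3-[3-acetyl-2,4-diacetoxy-6-(allyloxy)phenyl]-1,7-bis[4-(allyloxy)phenyl]heptane-1,5-diyl diacetate | C=CCOc1ccc(cc1)C(OC(C)=O)C[C@@H](c1c(OC(C)=O)c(C(C)=O)c(OC(C)=O)cc1OCC=C)C[C@H](OC(C)=O)CCc1ccc(OCC=C)cc1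
F2 | step 6 | (1RS,3S,5R)-3-[3-acetyl-6-(allyloxy)-2,4-dihydroxyphenyl]-1,7-bis[4-(allyloxy)phenyl]heptane-1,5-diyl diacetate | C=CCOc1ccc(cc1)C(OC(C)=O)C[C@@H](c1c(O)c(C(C)=O)c(O)cc1OCC=C)C[C@H](OC(C)=O)CCc1ccc(OCC=C)cc1
F3 | step 6 | (2R)-1-[(2R,4S)-8-acetyl-5-(allyloxy)-2-[4-(allyloxy)phenyl]-7-hydroxychroman-4-yl]-4-[4-(allyloxy)phenyl]butan-2-yl acetate | CC(=O)c1c(O)cc(OCC=C)c2c1O[C@@H](c1ccc(OCC=C)cc1)C[C@@H]2C[C@H](OC(C)=O)CCc1ccc(OCC=C)cc1
F4 | step 5 | (3R)-1-[4-(allyloxy)phenyl]hex-5-en-3-yl 4-(allyloxy)benzoate | C=CC[C@@H](CCc1ccc(OCC=C)cc1)OC(=O)c1ccc(OCC=C)cc1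
F5 | step 5 | [4-(allyloxy)phenyl][(3R)-1-[4-(allyloxy)phenyl]hex-5-en-3-yloxy]methyl acetate | C=CC[C@@H](CCc1ccc(OCC=C)cc1)OC(OC(C)=O)c1ccc(OCC=C)cc1
F6 | step 9 | tetrakis[(E)-prop-1-enyl] ether isomer of 19 | COc1cc(O/C=C/C)c2c(c1C(=O)/C=C/c1ccc(O/C=C/C)cc1)O[C@@H](c1ccc(O/C=C/C)cc1)C[C@@H]2C[C@H](O)CCc1ccc(O/C=C/C)cc1
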